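The unbranched octadecyl chain is disconnected at C7–C8 (C1 = the OCH2 carbon). This bond joins two plain methylenes of the stereochemically blank C2–C17 segment, remote from the ester and the 2,3-dihydroxyphenyl ring. Both carbons are therefore brought in as like-polarised terminal-alkene CH carbons. Cross-metathesis of an oct-7-enyl 2,3-dihydroxybenzoate with dodec-1-ene joins C7 to C8 as a double bond with loss of ethylene, and hydrogenation in the same flask erases the alkene. The precursor is the unprotected catechol ester carrying a C8 ω-alkenyl chain, made in one step from 2,3-dihydroxybenzoic acid.

Key step: step 2

Remark: chain carbons are numbered from the ester oxygen (C1 = OCH2, C18 = CH3). Compound 5 is expected as an E/Z mixture and is drawn as the E isomer; its geometry is irrelevant because it is saturated in the same flask. Compounds 1, 2 and 4 are taken as commercially available.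

Step 1
Reactants: 1 2,3-dihydroxybenzoic acid; 2 8-bromooct-1-ene
Product: 3 oct-7-en-1-yl 2,3-dihydroxybenzoate
Conditions: KHCO3 (1.2 equiv), DMF, 40 °C, N2
Reagents that add atoms: none
Why: Carboxylate O-alkylation (SN2): bicarbonate should ionise only the carboxylic acid and not the phenols, so the primary bromide is displaced by the carboxylate alone while the terminal alkene is inert.

Step 2
Reactants: 3 oct-7-en-1-yl 2,3-dihydroxybenzoate; 4 dodec-1-ene
Product: 6 Gentiside E (octadecyl 2,3-dihydroxybenzoate), via octadec-7-enyl ester 5 (not isolated)
Conditions: Grubbs II (3 mol %), 4 (4 equiv), CH2Cl2, 40 °C, Ar sweep; then EtOAc, 10 % Pd/C, H2 (1 atm), rt, same flask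
Reagents that add atoms: none
Why: The ruthenium alkylidene engages the terminal C7=C8 alkene of 3 and the terminal alkene of 4 by [2+2] cycloaddition/cycloreversion through ruthenacyclobutanes (Chauvin mechanism), joining the two internal CH carbons as the C7=C8 double bond of 5 and releasing ethylene, after which palladium-catalysed hydrogenation in the same flask saturates that bond. The closest known reaction type is cross-metathesis of two unhindered terminal (type I) olefins followed by one-pot hydrogenation. No ring is closed and no stereocentre is formed; the E/Z geometry of 5 is immaterial because both isomers give the same CH2–CH2 unit. The step needs cross- over homo-coupling, which the excess of inexpensive 4, the removal of ethylene and the reversible secondary metathesis of any homodimer of 3 should secure. It also needs the terminal double bonds to stay in place before metathesis, since migration would give chain homologues, and the mild temperature and short reaction time should favour this. Chemoselectivity rests on the substrate: the aryl ester and the neutral, hydrogen-bonded hydroxyls of the catechol ring should not bind or react with the Ru carbene, and the benzene ring and ester should survive Pd/C under 1 atm H2.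

Compound list
1 | 2,3-dihydroxybenzoic acid | OC(=O)c1cccc(O)c1O | starting material
2 | 8-bromooct-1-ene | C=CCCCCCCBr | starting material
3 | oct-7-en-1-yl 2,3-dihydroxybenzoate | C=CCCCCCCOC(=O)c1cccc(O)c1O | intermediate
4 | dodec-1-ene | C=CCCCCCCCCCC | starting material
5 | octadec-7-en-1-yl 2,3-dihydroxybenzoate (drawn as E; E/Z mixture expected; not isolated) | CCCCCCCCCC/C=C/CCCCCCOC(=O)c1cccc(O)c1O | intermediate
6 | Gentiside E, octadecyl 2,3-dihydroxybenzoate | CCCCCCCCCCCCCCCCCCOC(=O)c1cccc(O)c1O | target

Total step count: 2
Longest linear sequence: 2 steps (1 → 3 → 6)

Steps most likely to fail (the route has only two steps, so the key step is listed once for each of its two stages):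

1. Step 2, metathesis stage. Ruthenium-hydride species formed by catalyst decay may shift the terminal double bonds of 3 or 4 before metathesis, which after hydrogenation would give inseparable chain-length homologues. The statistical partition into homodimers may also erode the cross-product, and the catechol may slow the catalyst. The fallback makes the same C7–C8 bond directly between two sp3 carbons by a copper-catalysed Grignard alkylation (Kochi coupling). It sets out from 1. Carboxylate alkylation with excess 1,7-dibromoheptane (KHCO3, DMF, 40 °C) should give 7-bromoheptyl 2,3-dihydroxybenzoate F1. Silylation (TBSCl, imidazole, DMF, rt), which avoids phenoxide attack on the primary bromide, should give 7-bromoheptyl 2,3-bis(tert-butyldimethylsilyloxy)benzoate F2. Coupling with undecylmagnesium bromide (Li2CuCl4 cat., THF, −20 to 0 °C) should give octadecyl 2,3-bis(tert-butyldimethylsilyloxy)benzoate F3, the hindered aryl ester being expected to survive at this temperature. Desilylation (TBAF, AcOH, THF, 0 °C) comes back to the route at 6.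

2. Step 1. Competing etherification of a phenolic hydroxyl or double alkylation may occur, and the catechol may darken oxidatively in the basic medium. The fallback activates the alcohol instead of using an alkyl halide. It sets out from 1, which is esterified with oct-7-en-1-ol under Mitsunobu conditions (PPh3, DIAD, THF, 0 °C to rt). Only the carboxylic acid should be acidic enough to act as the nucleophile, so no base-generated phenoxide is involved. This comes back to the route at 3 without any new intermediate.

3. Step 2, hydrogenation stage. Ruthenium and phosphine residues may poison the palladium surface, leaving the C7=C8 bond partly unsaturated. The fallback sets out from 5, which is then isolated by chromatography after the metathesis stage and reduced without a metal by diimide (TsNHNH2, NaOAc, DME/H2O, reflux). This should saturate the isolated disubstituted alkene by concerted syn hydrogen transfer while leaving the ester and catechol untouched. It comes back to the route at 6 without any new intermediate.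

Further compounds
F1 | step 2 | 7-bromoheptyl 2,3-dihydroxybenzoate | BrCCCCCCCOC(=O)c1cccc(O)c1O
F2 | step 2 | 7-bromoheptyl 2,3-bis(tert-butyldimethylsilyloxy)benzoate | BrCCCCCCCOC(=O)c1cccc(O[Si](C)(C)C(C)(C)C)c1O[Si](C)(C)C(C)(C)C
F3 | step 2 | octadecyl 2,3-bis(tert-butyldimethylsilyloxy)benzoate | CCCCCCCCCCCCCCCCCCOC(=O)c1cccc(O[Si](C)(C)C(C)(C)C)c1O[Si](C)(C)C(C)(C)C
F0 | step 1 | none | none
F0 | step 2 | none | none
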